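The data were computed on assumed constants.

What was charged as X stays counted. In cedar's last reading the four species summed to 102 %, so I took whatever left X to stand in J, E or L.

- cedar: X 72 mM (fed, over 2.5 s); Z 1 mol%; run made earlier; the fed solution adds 1.0 times the starting volume
- flask: X 48 mM (fed, over 2.5 s); Z 1 mol%; time 6.0 min; the fed solution adds 1.0 times the starting volume

cedar run (percent of the X charged)

| time / s | E / % | X / % | L / % | J / % |
|---|---|---|---|---|
| 10.0 | 3.7 | 82.8 | 1.3 | 11.2 |
| 15.0 | 7.7 | 74.6 | 1.9 | 15.1 |
| 20.0 | 12.1 | 69.8 | 6.2 | 14.3 |
| 30.0 | 18.2 | 61.9 | 7.5 | 15.5 |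
| 40.0 | 24.2 | 53.5 | 9.9 | 13.9 |

(readings scatter by 1 percentage point)

1. where most of what was charged as X, at 6.0 min is found (L / X / E / J)
2. the largest share itself, whichever of these holds it, in percent of the X charged

The flask looked nearly like cedar, with the same loading and the same dosing time. Its Z charged stood at 0.667 of cedar's, but its clock ran 9.00 times as long as cedar's last reading. I multiplied Z charged by time, and the flask's product over that of cedar's last reading came to 6.00. I call this the catalyst reach. I assumed Z intact and every step first order in Z and in its substrate; on those terms, equal reach means equal composition. Cedar's last reading stands at a reach of one, with X at 53.5 %.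

Cedar's X fell by 0.582 in natural logarithm per unit of reach, a pseudo-first-order reading with its scatter. Extended to the flask, that line put my estimate of X at 2.91 %. In cedar's last reading E stood at 2.44 times L, so, neglecting J, I reckoned E at 68.9 %, the largest share in my estimate. But cedar's readings ended at 40.0 s, and my reckoning took Z as intact up to 6.0 min.

The forecast gave E at 56 %, lower than my figure, and said: “E is the largest either way.”

The flask gave E at 48.2 %, lower than both, with X at 25.3 %.

    X + Z ⇌ J + Z, rate k1*[X]*[Z] forward; the back reaction follows from the equilibrium constant (K = 0.730, k = 65.9 /M/s)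
    J + Z ⇌ L + Z, rate k2*[Z]*[J] forward; the back reaction follows from the equilibrium constant (K = 1.03, k = 67.7 /M/s)
    J + Z ⇌ E + Z, rate k3*[Z]*[J] forward; the back reaction follows from the equilibrium constant (K = 4.56, k = 190 /M/s)
    Z + J → D (k = 1.75 /M/s)

In the flask, X's half-life by its forward step alone, with the catalyst as charged, was 0.37 min, shorter than a half-life of Z of 2.07 min, reckoned from Z's fall to 13.4 % of the catalyst, taken as exponential. Weighted by Z's mean share of 43.1 %, the flask's reach shrank to 2.59, where cedar's line gives X 21.2 % against the 25.3 % found. The neighbour with 0.4 mol% of Z had a nominal reach of 2.40, and its Z ended at 12.6 % of the catalyst. Weighted the same way, its reach became 1.01, where cedar's line gives X 53.2 %, and that neighbour held X at 47.6 %.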